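The readings are simulated with constants of no real substance; the scatter is artificial.

Late in the birch run, which is this very flask followed so far, Z and L together hold 73.9% of the L charged at 5.00 d, and Z is still falling.

the same everywhere: L 0.050 M
- birch: Q 0.25 M; the very flask that is asked about, followed so far
- oak: Q 0.38 M; run made earlier
- flask: Q 0.250 M; time 8.0 d

birch run (percent of the L charged)

| time / d | Z / % | L / % |
|---|---|---|
| 0.417 | 48.5 | 49.6 |
| 0.833 | 46.8 | 48.4 |
| 1.25 | 44.3 | 48.6 |
| 2.50 | 38.4 | 44.7 |
| 5.00 | 31.3 | 42.6 |

oak run (percent of the L charged)

| time / h | Z / % | L / % |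
|---|---|---|
| 3.00 | 47.5 | 54.4 |
| 10.0 | 53.8 | 41.8 |
| 20.0 | 51.6 | 39.0 |
| 30.0 | 48.4 | 40.5 |
| 40.0 | 45.1 | 38.7 |

(each reading ± 1 percentage point)

- removed Z is counted in
- additions bring no volume worth counting

- Tuesday's: change nothing and wait 4.0 d more
- Friday's: at 8.0 d add Q, 100% of the amount charged, then wait 4.0 d
- Wednesday's: at 8.0 d add L, 50.0% of the amount charged, then wait 4.0 d
- Thursday's: at 8.0 d take out 90% of the Z then present, then wait 4.0 d

- Z, in percent of the L first charged, at 8.0 d
- what to do for the largest gain in Z; "none" if nothing gains more than 2 percentage points (Tuesday's / Friday's / Wednesday's / Thursday's / none)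
- Z present, with what was taken out counted in, in percent of the L first charged, after Friday's
- Z present, with what was taken out counted in, in percent of the L first charged, after Wednesday's

Read that drift as the bottom of a ladder of times. On the top rung, within hours, Z and L come to a fast pre-equilibrium: in the oak run Z already stands above L at 10.0 h.

The second rung is where that balance lies. In the birch run Z/L slips from 0.978 to 0.735, so I assume a coproduct that stays in solution, one for each L gone. The first birch reading then gives the balance quotient, [Z][coproduct]/([L][Q]), as 0.110. The oak run, with its richer Q, reads 0.107 at 10.0 h.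

On the bottom rung the pool L + Z of the birch run reads as draining at 0.0618 /d, a time of 16.2 d, far longer than the balance needs. So you can let the pool shrink and split it by the quotient at each moment.

My reckoning puts the pool at 61.4% at 8.0 d. Charging one Q to each unit lost, the quotient then gives Z as 25.0%. I expect a dose or removal to be answered in about 10.0 h, which is shorter than the 4.0 d of waiting. By my reckoning Thursday's banks 22.5% and lets L refill Z, so I take Thursday's.

The forecast says Z 25.7%, a little above mine, then Thursday's, with 21.5% after Friday's and 25% after Wednesday's. Its ground for the loss: “Z also drains irreversibly, since L+Z falls.”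

The flask gives Z 25.6% and Thursday's as best, gaining 9 percentage points. Friday's ends at 18.3%, and Wednesday's at 30.8%, above the forecast.

    L + Q ⇌ Z + G (K = 0.110, k = 0.750 /M/h)
    Q + Z → J (k = 0.0260 /M/h)

At 0.0969 d Z falls back 18 times faster than it goes on. At 8.00 d the net rate of making Z is 0.433 of the net rate of using it up. What stands in the flask at that time gives [Z][G]/([L][Q]) as 0.109. For the neighbour charged with 0.013 M of L, the quotient read earlier, 0.110, and that neighbour's own [Q] and [G] give Z/L of 2.26, and at 8.00 d it holds Z 30.5% against L 13.7%, a ratio of 2.23.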